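**Strategy.** The route rests on cutting the C3–C4 bond of ring C. C3 (carbinol) and C4 (ketone) are neighbouring oxygen-bearing carbons. Each is therefore traced back to a formyl group, and the two are rejoined by a SmI2 pinacol coupling. That single operation forges C3–C4, closes the six-membered ring C and places the C3 oxygen trans to the C2 phenyl. The transient C4 carbinol is then oxidised to the ketone. The precursor is an enantiopure dialdehyde: a ring A benzaldehyde bearing OMe, prenyl and a methoxymethyl (MOM) ether, whose hindered ortho oxygen (future O1) carries a CH(Ph)CHO arm. Its only stereocentre, the future C2, comes from methyl (S)-mandelate by Mitsunobu inversion.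

Key step: step 7

Remarks on the chemistry:
- Flavonoid numbering (O1, C2, C3, C4, C4a, C5–C8, C8a; ring A benzo, ring C pyran) is used for the cyclised compounds and for the atoms that become them.
- The target is (2R,3R), 2,3-trans. C3 is labelled S in the 3,4-diol and R in the 4-ketones although its geometry is unchanged, because C4 outranks C2 only once it is a carbonyl carbon.
- The dialdehyde is made without amine base and carried on the same day. Its C2–H is benzylic, alpha to oxygen and alpha to a formyl group.
- Assumption: commercial methyl (S)-mandelate of high enantiopurity is used.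

Step 1
Reactants: 1 2,4,6-trihydroxybenzaldehyde; 2 prenyl bromide (1-bromo-3-methylbut-2-ene)
Product: 3 2,4,6-trihydroxy-3-(3-methylbut-2-enyl)benzaldehyde
Conditions: KOH (1.0 equiv), H2O, 0 °C → rt, 1 in slight excess
Reagents that add atoms: none
Why: C-alkylation of an ambident phloroglucinol-type phenolate, in which water hydrogen-bonds the phenolate oxygens so the soft allylic bromide is taken at ring carbon, C3 and C5 are equivalent so only one mono-C-prenyl isomer can form, and the excess of 1 holds back a second prenylation.

Step 2
Reactants: 3 2,4,6-trihydroxy-3-(3-methylbut-2-enyl)benzaldehyde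
Product: 4 2,6-dihydroxy-4-methoxy-3-(3-methylbut-2-enyl)benzaldehyde
Conditions: Me2SO4 (1.0 equiv), K2CO3 (1.0 equiv), acetone, rt
Reagents that add atoms: dimethyl sulfate, COS(=O)(=O)OC
Why: Regioselective Williamson ether synthesis, since the 4-OH para to the formyl group is the most acidic hydroxyl and the only one that cannot hydrogen-bond to the carbonyl, so one equivalent of base and of the hard methylating agent should react there first.

Step 3
Reactants: 4 2,6-dihydroxy-4-methoxy-3-(3-methylbut-2-enyl)benzaldehyde
Product: 5 2-hydroxy-4-methoxy-6-(methoxymethoxy)-3-(3-methylbut-2-enyl)benzaldehyde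
Conditions: MOMCl (1.05 equiv), i-Pr2NEt, CH2Cl2, 0 °C
Reagents that add atoms: chloromethyl methyl ether (MOMCl), COCCl
Why: Selective MOM protection, because the 6-OH has an open flank (C5–H) whereas the 2-OH is wedged between prenyl and formyl and keeps the carbonyl hydrogen bond, the same bias that leaves this hydroxyl free when 3-prenylated acylphloroglucinols are MOM-protected.

Step 4
Reactants: 5 2-hydroxy-4-methoxy-6-(methoxymethoxy)-3-(3-methylbut-2-enyl)benzaldehyde; 6 methyl (S)-mandelate
Product: 7 methyl (R)-2-[2-formyl-5-methoxy-3-(methoxymethoxy)-6-(3-methylbut-2-enyl)phenoxy]-2-phenylacetate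
Conditions: PPh3, DIAD (added last), THF (0.5 M), 0 °C → rt
Reagents that add atoms: none
Why: Mitsunobu etherification, in which the acidic salicylaldehyde-type phenol displaces the oxyphosphonium group of the secondary alcohol by SN2 while the ester suppresses benzylic ionisation, so the (S) carbinol carbon is inverted to the (R) aryl ether that becomes C2.

Step 5
Reactants: 7 methyl (R)-2-[2-formyl-5-methoxy-3-(methoxymethoxy)-6-(3-methylbut-2-enyl)phenoxy]-2-phenylacetate
Product: 8 (R)-2-[2-(hydroxymethyl)-5-methoxy-3-(methoxymethoxy)-6-(3-methylbut-2-enyl)phenoxy]-2-phenylethanol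
Conditions: LiAlH4, THF, −20 → 0 °C; Na2SO4·10H2O quench; Et3N-washed silica
Reagents that add atoms: none
Why: Hydride reduction of ester and aldehyde by LiAlH4 is faster at low temperature than deprotonation at the stereocentre, and the MOM acetal, the aryl ethers and the trisubstituted alkene are inert to it.

Step 6
Reactants: 8 (R)-2-[2-(hydroxymethyl)-5-methoxy-3-(methoxymethoxy)-6-(3-methylbut-2-enyl)phenoxy]-2-phenylethanol
Product: 9 (R)-2-[2-formyl-5-methoxy-3-(methoxymethoxy)-6-(3-methylbut-2-enyl)phenoxy]-2-phenylacetaldehyde
Conditions: Dess–Martin periodinane (2.5 equiv), NaHCO3, CH2Cl2, 0 °C → rt; Et2O/pentane, filtration through Celite, toluene azeotrope, no chromatography, used at once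
Reagents that add atoms: none
Why: Dess–Martin oxidation converts both primary alcohols without any amine base, which avoids enolisation at C2 (racemisation or aldol attack on the aryl aldehyde), while NaHCO3 takes up the acetic acid that could ionise the electron-rich benzylic alcohol or the MOM acetal.

Step 7
Reactants: 9 (R)-2-[2-formyl-5-methoxy-3-(methoxymethoxy)-6-(3-methylbut-2-enyl)phenoxy]-2-phenylacetaldehyde
Product: 11 (2R,3S,4S)-7-methoxy-5-(methoxymethoxy)-8-(3-methylbut-2-enyl)-2-phenylchroman-3,4-diol, via samarium diolate 10 (not isolated)
Conditions: SmI2 (2.5 equiv, 0.1 M), THF, −78 → −30 °C, slow addition of 9 (final 0.01 M), no HMPA; then aq. NaHCO3; Et3N-washed silica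
Reagents that add atoms: none
Why: One SmI2 transfers an electron to the conjugated C4 formyl group, the aryl-stabilised samarium ketyl attacks the carbon of the tethered C3 formyl group, and a second SmI2 reduces the oxygen radical so formed, leaving diolate 10, which aqueous NaHCO3 protonates. The closest known reaction type is the SmI2-mediated intramolecular pinacol coupling of 1,6-dialdehydes to cyclic cis-1,2-diols. Ring C (O1–C2–C3–C4–C4a–C8a) closes in the 6-exo-trig mode, since the attacked C=O bond stays outside the new ring. C3 is controlled by the existing C2 centre, because in the half-chair transition state the C2 phenyl lies pseudo-equatorial and the bulky samarium-bound oxygen at C3 takes the equatorial site on the opposite ring face, which is the 2,3-trans relation (3S in 11). C4 is controlled by trivalent samarium bridging both oxygens, which holds them on one face (3,4-cis, 4S) with a pseudo-axial C4–O bond that also escapes the peri C5 substituent, and a C4 epimer would do no harm because step 8 erases this centre. The step needs the aryl aldehyde to be reduced first and ring closure to outrun expulsion of the aryloxide from C2, enolisation at C2 and intermolecular coupling, which the substrate secures through conjugation of the C4 carbonyl, chelation of samarium by the C5 acetal oxygen and a short tether containing two ring A atoms, backed by low temperature and slow addition into excess reductant.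

Step 8
Reactants: 11 (2R,3S,4S)-7-methoxy-5-(methoxymethoxy)-8-(3-methylbut-2-enyl)-2-phenylchroman-3,4-diol
Product: 12 (2R,3R)-3-hydroxy-7-methoxy-5-(methoxymethoxy)-8-(3-methylbut-2-enyl)-2-phenylchroman-4-one
Conditions: activated MnO2 (excess), CH2Cl2, rt
Reagents that add atoms: none
Why: Chemoselective benzylic oxidation with MnO2, in which the C4 carbinol is activated by the tri-oxygenated ring A and gives a strongly conjugated aryl ketone while the saturated C3 carbinol is not a substrate, and the neutral medium leaves C2 and C3 untouched as the C4 stereocentre disappears.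

Step 9
Reactants: 12 (2R,3R)-3-hydroxy-7-methoxy-5-(methoxymethoxy)-8-(3-methylbut-2-enyl)-2-phenylchroman-4-one
Product: 13 (2R,3R)-3,5-dihydroxy-7-methoxy-8-(3-methylbut-2-enyl)-2-phenylchroman-4-one (CNP0400369.2)
Conditions: HCl (cat., 2 M aq), MeOH, 40 °C
Reagents that add atoms: none
Why: Acid-catalysed acetal exchange (MOM cleavage) removes the only acid-labile group, helped by the hydrogen bond between the freed 5-OH and C4=O, while the prenyl group has no free ortho hydroxyl to cyclise onto and the 2,3-trans arrangement is the stable one, so no stereocentre should move.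

**Compound list**

1 | 2,4,6-trihydroxybenzaldehyde | O=Cc1c(O)cc(O)cc1O | starting material
2 | prenyl bromide (1-bromo-3-methylbut-2-ene) | CC(C)=CCBr | starting material
3 | 2,4,6-trihydroxy-3-(3-methylbut-2-enyl)benzaldehyde | O=Cc1c(O)cc(O)c(CC=C(C)C)c1O | intermediate
4 | 2,6-dihydroxy-4-methoxy-3-(3-methylbut-2-enyl)benzaldehyde | COc1cc(O)c(C=O)c(O)c1CC=C(C)C | intermediate
5 | 2-hydroxy-4-methoxy-6-(methoxymethoxy)-3-(3-methylbut-2-enyl)benzaldehyde | COc1cc(OCOC)c(C=O)c(O)c1CC=C(C)C | intermediate
6 | methyl (S)-mandelate | COC(=O)[C@@H](O)c1ccccc1 | starting material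
7 | methyl (R)-2-[2-formyl-5-methoxy-3-(methoxymethoxy)-6-(3-methylbut-2-enyl)phenoxy]-2-phenylacetate | COc1cc(OCOC)c(C=O)c(c1CC=C(C)C)O[C@H](c1ccccc1)C(=O)OC | intermediate
8 | (R)-2-[2-(hydroxymethyl)-5-methoxy-3-(methoxymethoxy)-6-(3-methylbut-2-enyl)phenoxy]-2-phenylethanol | COc1cc(OCOC)c(CO)c(c1CC=C(C)C)O[C@H](c1ccccc1)CO | intermediate
9 | (R)-2-[2-formyl-5-methoxy-3-(methoxymethoxy)-6-(3-methylbut-2-enyl)phenoxy]-2-phenylacetaldehyde | COc1cc(OCOC)c(C=O)c(c1CC=C(C)C)O[C@H](c1ccccc1)C=O | intermediate
10 | bis(diiodosamarium) 3,4-diolate of diol 11, same configuration at C2, C3 and C4 (not isolated) | COc1cc(OCOC)c2c(c1CC=C(C)C)O[C@H](c1ccccc1)[C@@H](O[Sm](I)I)[C@H]2O[Sm](I)I | intermediate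
11 | (2R,3S,4S)-7-methoxy-5-(methoxymethoxy)-8-(3-methylbut-2-enyl)-2-phenylchroman-3,4-diol (2,3-trans, 3,4-cis) | COc1cc(OCOC)c2c(c1CC=C(C)C)O[C@H](c1ccccc1)[C@@H](O)[C@H]2O | intermediate
12 | (2R,3R)-3-hydroxy-7-methoxy-5-(methoxymethoxy)-8-(3-methylbut-2-enyl)-2-phenylchroman-4-one | COc1cc(OCOC)c2c(c1CC=C(C)C)O[C@H](c1ccccc1)[C@@H](O)C2=O | intermediate
13 | (2R,3R)-3,5-dihydroxy-7-methoxy-8-(3-methylbut-2-enyl)-2-phenylchroman-4-one | COc1cc(O)c2c(c1CC=C(C)C)O[C@H](c1ccccc1)[C@@H](O)C2=O | target

**Totals.** Total step count: 9. Longest linear sequence: 9 steps (1 → 13); 2 and 6 enter as purchased building blocks.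

**Steps most likely to fail**

1. Step 7.
   - What may go wrong: electron transfer to the aliphatic carbonyl followed by reductive cleavage of the C2–O1 bond; loss of configuration at C2 by enolisation before closure; plain reduction of the formyl groups; or intermolecular coupling.
   - Fallback: electron-transfer chemistry is replaced by a neutral tin hydride radical chain. Setting out from 9, Bu3SnH with AIBN in benzene at 80 °C adds a stannyl radical reversibly to a carbonyl oxygen. The benzylic O-stannyl ketyl at C4 is the favoured chain carrier and closes onto the C3 formyl group in the same 6-exo sense. Hydrogen transfer from Bu3SnH should then give the 4-O-tributylstannyl ether F1, which loses tin on moist silica gel and comes back to the route at 11.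
   - No low-valent metal is present, so the two-electron reduction that drives aryloxide loss is not available.

2. Step 8.
   - What may go wrong: oxidative scission of the cis-glycol C3–C4 bond on the oxide surface; sluggish reaction of the pseudo-axial, peri-shielded C4 carbinol; or further oxidation toward the flavonol level.
   - Fallback: reliance on a selective oxidant is replaced by a temporary block on O3. Setting out from 11, TESCl (1 equiv) with imidazole in CH2Cl2 at −20 °C should silylate the equatorial, less shielded C3 hydroxyl to the 3-O-triethylsilyl diol F2. Dess–Martin periodinane with NaHCO3 then oxidises the only free carbinol to the 3-O-triethylsilyl ketone F3. The HCl/MeOH conditions of step 9 remove the silyl ether and the MOM acetal together, so the sequence comes back at 13 at the cost of one extra step.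

3. Step 4.
   - What may go wrong: slow attack by the hindered, hydrogen-bonded phenol, so that the activated alcohol is diverted to alkylation of the hydrazide; or partial ionisation at the benzylic carbon with erosion of enantiopurity.
   - Fallback: activation is separated from displacement. Setting out from 6, MsCl and Et3N in CH2Cl2 at 0 °C give methyl (S)-2-(methylsulfonyloxy)-2-phenylacetate F4. The weakly basic phenoxide of 5 (Cs2CO3, MeCN, rt) displaces the sulfonate by SN2 with inversion, and the sequence comes back at 7.

**Further compounds**

F1 | step 7 | (2R,3R,4S)-7-methoxy-5-(methoxymethoxy)-8-(3-methylbut-2-enyl)-2-phenyl-4-(tributylstannyloxy)chroman-3-ol (4-O-tributylstannyl ether of 11) | COc1cc(OCOC)c2c(c1CC=C(C)C)O[C@H](c1ccccc1)[C@@H](O)[C@H]2O[Sn](CCCC)(CCCC)CCCC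
F2 | step 8 | (2R,3S,4S)-7-methoxy-5-(methoxymethoxy)-8-(3-methylbut-2-enyl)-2-phenyl-3-(triethylsilyloxy)chroman-4-ol | COc1cc(OCOC)c2c(c1CC=C(C)C)O[C@H](c1ccccc1)[C@@H](O[Si](CC)(CC)CC)[C@H]2O
F3 | step 8 | (2R,3R)-7-methoxy-5-(methoxymethoxy)-8-(3-methylbut-2-enyl)-2-phenyl-3-(triethylsilyloxy)chroman-4-one | COc1cc(OCOC)c2c(c1CC=C(C)C)O[C@H](c1ccccc1)[C@@H](O[Si](CC)(CC)CC)C2=O
F4 | step 4 | methyl (S)-2-(methylsulfonyloxy)-2-phenylacetate | COC(=O)[C@@H](OS(C)(=O)=O)c1ccccc1
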